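**Assumption:** cudraflavone C is achiral (no stereocenters), so no enantioselective step is needed. The single "enantiomer" is the molecule itself.

## Retrosynthetic overview
1. Cudraflavone C comes from global removal of four MOM groups from the tetra-MOM flavone **11**.
2. **11** is formed in the key step: an aroyl radical from salicylaldehyde **7** adds to the prenyl-bearing carbon of diarylalkyne **10**, and the resulting vinyl radical/cation closes onto the phenol oxygen. This forms C4–C3 and C2–O1 and closes the pyranone ring last.
3. Aldehyde **7** is built from resorcinol by C2 lithiation/prenylation, Ir-catalysed C5–H borylation and oxidation, then ortho-formylation. Alkyne **10** is built from resorcinol (via an aryl iodide) and prenylacetylene, which is made from prenyl bromide and acetylide.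
4. Both aromatic rings are made first from resorcinol. The only ring formed late is the γ-pyranone.

## Route

**Step 1**
Reactants: 1 resorcinol
Product: 2 1,3-bis(methoxymethoxy)benzene
Conditions: NaH, MOMCl, THF/DMF, 0 °C → rt
Reagents that add atoms: MOMCl, ClCOC
Why: Williamson-type acetal protection gives a bis-MOM arene whose OMOM groups later direct lithiation and survive base, organolithiums and radical conditions.

**Step 2**
Reactants: 2 1,3-bis(methoxymethoxy)benzene; 3 prenyl bromide
Product: 4 2-prenyl-1,3-bis(methoxymethoxy)benzene
Conditions: n-BuLi, THF, 0 °C, 2 h; then CuI (10 mol%), 3, −78 °C → rt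
Reagents that add atoms: none
Why: The two OMOM groups direct metalation to C2 (directed ortho-metalation); Cu-catalysed SN2 allylation then puts the prenyl group between the two oxygens, which becomes C6 of the flavone.

**Step 3**
Reactants: 4
Product: 5 pinacol boronate at C5 of 4
Conditions: B2pin2, [Ir(cod)OMe]2 (1.5 mol%), dtbpy (3 mol%), THF, 80 °C
Reagents that add atoms: B2pin2, CC1(C)OB(OC1(C)C)B1OC(C)(C)C(C)(C)O1
Why: Ir-catalysed C–H borylation is sterically controlled and goes to C5, the only C–H meta to all three substituents. This sets up the third 1,3,5-oxygen without needing phloroglucinol.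

**Step 4**
Reactants: 5
Product: 6 4-prenyl-3,5-bis(methoxymethoxy)phenol
Conditions: 30% H2O2, NaOH, THF/H2O, 0 °C → rt
Reagents that add atoms: hydrogen peroxide, OO
Why: Oxidative deborylation (C–B to C–OH with retention of position) gives a phloroglucinol pattern in which only the future ring oxygen (C8a–O) is free.

**Step 5**
Reactants: 6
Product: 7 2-hydroxy-4,6-bis(methoxymethoxy)-5-prenylbenzaldehyde
Conditions: MgCl2, Et3N, (CH2O)n, MeCN, 75 °C
Reagents that add atoms: paraformaldehyde, C=O
Why: Casnati–Skattebøl ortho-formylation occurs only next to the free OH, and the two ortho positions are equivalent by symmetry, so there is no regiochemical issue.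

**Step 6**
Reactants: 2
Product: 8 4-iodo-1,3-bis(methoxymethoxy)benzene
Conditions: NIS, NaHCO3, MeCN, 0 °C
Reagents that add atoms: NIS, O=C1CCC(=O)N1I
Why: Electrophilic iodination goes ortho to one OMOM and para to the other (C4), which gives the 2,4-dioxygenated B-ring attachment point.

**Step 7**
Reactants: 3 prenyl bromide
Product: 9 prenylacetylene (5-methylhex-4-en-1-yne)
Conditions: LiC≡CH·ethylenediamine, DMSO, rt
Reagents that add atoms: lithium acetylide, [Li+].[C-]#C
Why: SN2 alkylation of an acetylide with a primary allylic bromide keeps the normal (not reverse) prenyl connectivity.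

**Step 8**
Reactants: 8 aryl iodide; 9 prenylacetylene
Product: 10 1-[2,4-bis(methoxymethoxy)phenyl]-5-methylhex-4-en-1-yne
Conditions: PdCl2(PPh3)2 (5 mol%), CuI (10 mol%), Et3N, THF, 50 °C, sealed tube
Reagents that add atoms: none
Why: Sonogashira coupling joins the aryl iodide to the terminal alkyne and leaves the trisubstituted alkene and MOM groups untouched.

**Step 9 (key step)**
Reactants: 7 salicylaldehyde; 10 diarylalkyne (2 equiv)
Product: 11 2-[2,4-bis(MOMO)phenyl]-3,6-diprenyl-5,7-bis(MOMO)chromone
Conditions: TBADT (2 mol%), Na2S2O8 (2 equiv), Na2HPO4, MeCN, 390 nm LEDs, 25 °C, 16 h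
Reagents that add atoms: none
Why: Proposed new method: excited decatungstate abstracts the formyl hydrogen to give an aroyl radical, which adds to the prenyl-bearing alkyne carbon. This gives an α-aryl vinyl radical that is stabilised and then oxidised by persulfate to a vinyl cation, made very stable by the o,p-dialkoxyaryl group. The ortho phenol traps the cation in a 6-membered ring closure, so C4–C3 and C2–O1 form in one operation with loss of 2 H. The closest known chemistry is radical hydroacylation of alkynes combined with radical-polar-crossover oxidative cyclisation of 2'-hydroxychalcones. There is no stereocenter to set.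

**Step 10**
Reactants: 11
Product: 12 cudraflavone C
Conditions: 2 M HCl, THF/MeOH (1:2), 40 °C, 6 h, monitored by TLC
Reagents that add atoms: none
Why: Acid hydrolysis of the four aryl MOM acetals (released as MeOCH2OMe) frees all four phenols. Mild, short exposure avoids acid cyclisation of the prenyl groups onto neighbouring OH groups.

## Compound list
1 | resorcinol | Oc1cccc(O)c1 | starting material
2 | 1,3-bis(methoxymethoxy)benzene | COCOc1cccc(OCOC)c1 | intermediate
3 | prenyl bromide | CC(C)=CCBr | starting material
4 | 2-prenyl-1,3-bis(methoxymethoxy)benzene | COCOc1cccc(OCOC)c1CC=C(C)C | intermediate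
5 | 5-(Bpin)-2-prenyl-1,3-bis(MOMO)benzene | COCOc1cc(B2OC(C)(C)C(C)(C)O2)cc(OCOC)c1CC=C(C)C | intermediate
6 | 4-prenyl-3,5-bis(MOMO)phenol | COCOc1cc(O)cc(OCOC)c1CC=C(C)C | intermediate
7 | 2-hydroxy-4,6-bis(MOMO)-5-prenylbenzaldehyde | O=Cc1c(O)cc(OCOC)c(CC=C(C)C)c1OCOC | intermediate
8 | 4-iodo-1,3-bis(MOMO)benzene | COCOc1ccc(I)c(OCOC)c1 | intermediate
9 | prenylacetylene | CC(C)=CCC#C | intermediate
10 | 1-[2,4-bis(MOMO)phenyl]-5-methylhex-4-en-1-yne | COCOc1ccc(C#CCC=C(C)C)c(OCOC)c1 | intermediate
11 | tetra-MOM-protected cudraflavone C | COCOc1cc2oc(-c3ccc(OCOC)cc3OCOC)c(CC=C(C)C)c(=O)c2c(OCOC)c1CC=C(C)C | intermediate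
12 | cudraflavone C | CC(C)=CCc1c(O)cc2oc(-c3ccc(O)cc3O)c(CC=C(C)C)c(=O)c2c1O | target

## Totals
Total steps: 10. Longest linear sequence: 7 (1 → 2 → 4 → 5 → 6 → 7 → 11 → 12).

## Three steps most likely to fail
1. **Step 9 (radical annulation).** The aroyl radical is hindered and electron-rich, and it competes with allylic HAT on the prenyl groups, Dakin-type oxidation and phenol oxidation.
   Fallback (different approach): add lithiated 2,4-bis(MOMO)phenylacetylene to an O-silyl version of 7, oxidise with MnO2 to the ynone, and unmask the phenol with TBAF to trigger 6-endo oxa-Michael closure to the 3-H flavone. Then install the 3-prenyl group by C3 iodination and prenyl cross-coupling.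
2. **Step 3 (Ir borylation).** The trisubstituted arene carries a prenyl alkene, and borylation may be slow or give alkene hydroboration.
   Fallback: introduce the third oxygen before the prenyl group. Borylate and oxidise 2 to 3,5-bis(MOMO)phenol, protect the OH as a pivalate, then do lithiation/prenylation between the two OMOM groups, remove the pivalate, and continue with the formylation.
3. **Step 10 (global MOM removal).** The acid may cyclise the prenyl groups onto the adjacent 5-/7-/2'-OH groups.
   Fallback: rerun the sequence with SEM ethers instead of MOM ethers and remove them at the end with fluoride (TBAF/ethylenediamine), with no acid.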